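## The problem

Compound 17, octadecyl 3-(2,4-dihydroxy-3-methoxyphenyl)propanoate, is a 1,2,3,4-tetrasubstituted benzene. C1 carries the propanoate chain, C2 a free hydroxyl, C3 a methoxy group, C4 a second free hydroxyl, and C5 and C6 carry hydrogen. There are no stereocentres, so the difficulty is purely positional: four different contiguous substituents, with the only O-methyl group on the middle oxygen. Substitution or selective alkylation of a preformed pyrogallol-type arene does not deliver that pattern cleanly.

Three features limit the reagents that can be used late in the route:
- The 2,4-dioxygenated ring is an electron-rich resorcinol, easily oxidised or attacked by electrophiles.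
- The C2 hydroxyl can close onto the ester carbonyl under acid or heat, giving a six-membered dihydrocoumarin lactone and expelling the fatty alcohol.
- The waxy octadecyl ester rules out hydroxide, alkoxide and hydride reagents.

A good route therefore brings the ester in at its final oxidation level, avoids phenol protecting groups, and ends under mild, non-oxidising conditions. The enabling feature is that C2, C3 and C4 with their oxygens, plus C5, have the carbon and oxidation pattern of a 2-alkoxyacetoacetate (ester carbon, alkoxylated α-carbon, ketone carbon, methyl carbon). C1 and C6 form a two-carbon unit bearing only the side chain. The ring can be built from a fully oxygenated butadiene and a two-carbon partner whose C1 substituent directs the union and then leaves to supply the last double bond.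

## Retrosynthesis

**17 back to 15 (through 16).** No skeletal bond is cut. The C1=C6 double bond of 17 is traced to a nitro group on C1 and a hydrogen on C6, and the two phenols to ring ketones. This gives nitro dione 15, with enedione 16 as the transient link. The advantage over dehydrogenating a nitro-free dione is that the arene oxidation level is reached by elimination, so no oxidant meets the resorcinol and both hydroxyls appear unprotected in the last step. The forward reaction must remove a C6 hydrogen that no carbonyl activates, with a base that leaves the octadecyl ester alone.

**15 back to 6 and 13 (through 14).** Cutting C5–C6 and C1–C2 divides the ring into the four-carbon piece C2–C5 (diene 6) and the two-carbon piece C1/C6 (nitroalkene 13), joined through silylated cycloadduct 14. Other (4+2) partitions either spread the three oxygens over both partners or put the side chain on a diene terminus. This partition keeps every oxygen on one acetoacetate-like fragment and leaves a dienophile with one substituent. The polarity also matches: the unsubstituted terminus of 6 is its most nucleophilic carbon and the methylene of 13 its most electrophilic, so C5–C6 forms first and regiochemistry is not in doubt. Both precursors are acyclic and free of stereochemical content. The forward step must close the second bond, C1–C2, between two fully substituted carbons instead of stopping at a conjugate adduct.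

**6 back to 4 and 3 (through 5).** Only O–Si bonds are cut. Diene 6 is the bis-silyl dienol ether of keto ester 3, reached through mono-silyl enol ether 4 and lithium dienolate 5. Two-stage silylation is preferred over a single double enolisation because it fixes which oxygen is silylated under equilibrium control (the ketone oxygen, toward C2) and which under kinetic control (the ester oxygen, after γ-deprotonation). The forward steps need strictly anhydrous, non-aqueous isolation.

**3 back to 2 and 1.** The C–OMe bond at the α-carbon is cut, leading to diazo keto ester 2 and methyl acetoacetate 1. Carbenoid O–H insertion is preferred over displacing an α-halo keto ester with methoxide, which competes with acyl cleavage, and over a crossed Claisen condensation, which gives mixtures. The precursor is a bulk chemical; the forward sequence is a diazo transfer and a catalytic insertion.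

**13 back to 11, then 9 and 10 (through 12).** The C=C bond of 13 is traced to β-nitro alcohol 11 (activated as mesylate 12). The bond between the nitro-bearing carbon and the hydroxymethyl carbon is then cut to give nitro ester 9 and formaldehyde 10. Formaldehyde is the simplest source of the future C6, and the nitro group that later leaves is the same group that makes this C–C bond possible. The forward nitroaldol must stop after one hydroxymethylation, and the dehydration must not isomerise or polymerise the terminal nitroalkene.

**9 back to 7 and 8.** Cutting the bond between the nitromethane carbon (future C1) and the acrylate β-carbon gives nitromethane 7 and octadecyl acrylate 8. The octadecyl ester is bought as part of 8, so the route needs no esterification with a fatty alcohol. The forward conjugate addition must be kept at mono-addition.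

## Roads not taken

**Alternative 1: aryne carbomagnesiation with oxidative trapping.**
- Cut: the C1–side-chain bond and the C2–O bond, both across an aryne.
- Forward key step: a hindered lithium amide converts bromoarene A1 into a 3-methoxyaryne. Grignard reagent A2 adds at the carbon distal to the methoxy group. The resulting arylmagnesium, now ortho to the methoxy group, is borylated and oxidised to phenol A3.
- Merits: two adjacent substituents are set in one operation. Regiochemistry follows the well-understood inductive polarisation of 3-alkoxyarynes. The ring is bought, so nothing depends on a sensitive diene.
- Weak points: the chain arrives as a masked aldehyde. After A3 the route still needs unmasking, oxidation to the acid, esterification with A4 and debenzylation. The oxidation and esterification are carried out on an ortho-hydroxyaryl propanoic acid derivative, which is set up to lactonise. The amide base and A2 also compete for the aryne and for the bromide.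
- Comparison: this road is more secure in regiochemistry. The chosen plan answers with a chain that is already the octadecyl ester and with no protecting groups, and so has fewer operations after its key step.

**Alternative 2: hydroalkoxycarbonylation of a vinylarene.**
- Cut: the bond from the α-carbon to the carbonyl carbon, and the acyl–oxygen bond.
- Forward key step: vinylarene A5, A6 and A4 combine under a palladium catalyst with a bulky chelating bis(di-tert-butylphosphine) and a sulfonic acid to give linear ester A7. Only hydrogenolysis of two benzyl ethers then remains.
- Merits: it is the shortest and most atom-economical road, the fatty ester forms directly, and linear selectivity with this ligand class is established for styrenes.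
- Weak points: it needs a regiodefined tetrasubstituted arene to begin with, two benzyl groups, and pressurised A6. An electron-rich ortho-alkoxystyrene in strong acid can also oligomerise or add A4 at the benzylic carbon.
- Comparison: on step count and precedent for each operation this road is at least as good as the chosen one, and probably better if a suitable arene can be bought. The chosen plan places all four ring substituents by construction from C1 to C4 feedstocks, uses no phenol protection and no pressure equipment, and lets analogues be made by changing the nitroalkene alone.

**Alternative 3: Claisen cyclisation of a symmetric keto diester, then aromatisation.**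
- Cut: the C3–C4 bond.
- Forward key step: a tert-butoxide base forms the enolate of A8 at the methoxy-bearing methylene, which attacks one of the two equivalent ester arms to give dione A9 and release A4.
- Merits: robust, cheap carbonyl chemistry. The symmetry removes the question of which ester is attacked, and deprotonation of A9 drives the equilibrium.
- Weak points: A9 is the nitro-free analogue of 15 and is two hydrogens short of the arene. Reaching 17 needs a dehydrogenation, so an oxidant or hot palladium must act on a substrate whose product is an oxidisable resorcinol prone to lactonise. The heptanedioate backbone of A8 can also close on itself in a competing Dieckmann reaction, and making A8 requires double alkylation on the less acidic side of a methoxymethyl ketone.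
- Comparison: this road uses more forgiving reagents and scales more easily. The chosen plan builds the same ring one oxidation level higher, with the nitro group supplying the missing unsaturation as a leaving group, at the cost of handling a moisture-sensitive diene and a polymerisable nitroalkene.

Key step: step 8

Remark: the target is achiral. The stereocentres that appear in 3, 11, 12, 14, 15 and 16 are formed without control and are all erased, so these compounds are carried as racemates or diastereomer mixtures and their SMILES carry no configuration.

## Route

Step 1
Reactants: 1 methyl acetoacetate
Product: 2 methyl 2-diazo-3-oxobutanoate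
Conditions: 4-acetamidobenzenesulfonyl azide, Et3N, MeCN, 0 °C to rt
Reagents that add atoms: 4-acetamidobenzenesulfonyl azide, CC(=O)Nc1ccc(cc1)S(=O)(=O)N=[N+]=[N-]
Why: Regitz diazo transfer to an active methylene compound; the doubly activated C2 is the only site acidic enough for Et3N, and the sulfonamide by-product is removed by filtration and washing.

Step 2
Reactants: 2 methyl 2-diazo-3-oxobutanoate
Product: 3 methyl 2-methoxy-3-oxobutanoate (racemic)
Conditions: Rh2(OAc)4 (1 mol%), MeOH, CH2Cl2, 40 °C, slow addition of 2
Reagents that add atoms: methanol, CO
Why: Rhodium carbenoid O–H insertion into an alcohol, a standard route to 2-alkoxy-1,3-dicarbonyl compounds; slow addition keeps the diazo concentration low and suppresses carbene dimerisation.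

Step 3
Reactants: 3 methyl 2-methoxy-3-oxobutanoate
Product: 4 methyl 2-methoxy-3-(trimethylsilyloxy)but-2-enoate (E/Z mixture)
Conditions: Me3SiCl, Et3N, toluene, rt
Reagents that add atoms: chlorotrimethylsilane, C[Si](C)(C)Cl
Why: O-silylation of a β-keto ester under equilibrating amine conditions gives the conjugated silyl enol ether toward C2, as for 2-substituted acetoacetates; the product is isolated by filtration of the ammonium salt and concentration without water.

Step 4
Reactants: 4 methyl 2-methoxy-3-(trimethylsilyloxy)but-2-enoate
Product: 6 1,2-dimethoxy-1,3-bis(trimethylsilyloxy)buta-1,3-diene (either geometry at the tetrasubstituted double bond), via lithium dienolate 5 (not isolated)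
Conditions: LiN(iPr)2, THF, −78 °C; then Me3SiCl, −78 °C to rt; non-aqueous work-up
Reagents that add atoms: chlorotrimethylsilane, C[Si](C)(C)Cl
Why: Kinetic γ-deprotonation of the methyl group of a β-silyloxy enoate and O-silylation of the ester dienolate, the standard second stage in making 1-alkoxy-1,3-bis(silyloxy)butadienes; the hard silyl chloride reacts at oxygen.

Step 5
Reactants: 7 nitromethane; 8 octadecyl acrylate
Product: 9 octadecyl 4-nitrobutanoate
Conditions: MeNO2 (10 equiv), DBU (0.1 equiv), THF, 0 °C to rt
Reagents that add atoms: none
Why: Michael addition of a nitronate to an acrylate; the large excess of nitromethane keeps the reaction at mono-addition, and the catalytic amidine does not touch the ester.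

Step 6
Reactants: 9 octadecyl 4-nitrobutanoate; 10 formaldehyde (used as paraformaldehyde)
Product: 11 octadecyl 5-hydroxy-4-nitropentanoate (racemic)
Conditions: (CH2O)n (1.05 equiv), Et3N (0.2 equiv), THF/i-PrOH, rt
Reagents that add atoms: none
Why: Henry (nitroaldol) reaction of a primary nitroalkane with formaldehyde; limiting the aldehyde to about one equivalent holds the reaction at the mono-adduct, and the new stereocentre is uncontrolled and removed in step 7.

Step 7
Reactants: 11 octadecyl 5-hydroxy-4-nitropentanoate
Product: 13 octadecyl 4-nitropent-4-enoate, via nitro mesylate 12 (not isolated)
Conditions: MsCl, i-Pr2NEt, CH2Cl2, −30 to 0 °C; cold dilute acid wash; used at once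
Reagents that add atoms: none
Why: Mesylation of a β-nitro alcohol and E1cB loss of methanesulfonate through the nitronate, the standard dehydration to conjugated nitroalkenes; the hindered amine, low temperature and prompt acidic wash limit polymerisation and double-bond migration.

Step 8
Reactants: 6 1,2-dimethoxy-1,3-bis(trimethylsilyloxy)buta-1,3-diene; 13 octadecyl 4-nitropent-4-enoate
Product: 15 octadecyl 3-(3-methoxy-1-nitro-2,4-dioxocyclohexyl)propanoate (racemic diastereomer and enol mixture), via silylated cycloadduct 14 (not isolated)
Conditions: 6 (1.5 equiv), toluene, −20 °C to rt; then 1 M HCl, THF, 0 °C
Reagents that add atoms: none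
Why: This is a normal-demand Diels-Alder reaction between a very electron-rich tetraoxygenated butadiene and a 1,1-disubstituted nitroalkene; the closest known type is the cycloaddition of 1,1-dialkoxy-3-silyloxybutadienes and 1-alkoxy-3-silyloxybutadienes with nitroalkenes used as regiocontrolling alkyne equivalents, and this particular pairing is untested. The reaction is concerted but strongly asynchronous: the unsubstituted diene terminus (future C5) bonds first to the nitroalkene methylene (C6), and the nitro-bearing carbon (C1) then bonds to the ketene acetal carbon (C2). The six-membered carbocycle closes in the (4+2) mode from four diene carbons and two dienophile carbons; in the stepwise limit the second bond is a 6-exo-trig attack of the nitronate carbon on the silyloxy(methoxy)carbenium carbon. Regioselectivity is the selectivity that matters, and the substrates secure it because the largest HOMO coefficient of 6 and the largest LUMO coefficient of 13 both lie on their CH2 termini. Running the reaction thermally in a non-polar solvent without a Lewis acid disfavours the two escapes from ring closure: silyl transfer to the nitronate (open-chain Mukaiyama-Michael product) and the hetero-Diels-Alder mode in which the nitroalkene acts as a heterodiene. Cold dilute acid then cleaves the silyl enol ether to the C4 ketone and collapses the mixed silyl methyl ketal to the C2 ketone with loss of methanol, so all three oxygens arrive from the diene. The stereocentres at C1 and C2 of 14 and at C1 and C3 of 15 are uncontrolled and need not be controlled, since each becomes an sp2 carbon in step 9.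

Step 9
Reactants: 15 octadecyl 3-(3-methoxy-1-nitro-2,4-dioxocyclohexyl)propanoate
Product: 17 octadecyl 3-(2,4-dihydroxy-3-methoxyphenyl)propanoate, via enedione 16 (not isolated)
Conditions: DBU (2.5 equiv), dry THF, 0 °C to rt, Ar; then cold aqueous NaH2PO4
Reagents that add atoms: none
Why: Base-induced elimination of nitrous acid from a tertiary α-nitro ketone (nitro as leaving group, E2-type, as known for 2-alkyl-2-nitrocycloalkanones) gives the C1=C6 enone 16, whose two remaining ketones enolise at once because the enol form is a benzene ring. Under base the C2 phenoxide cannot displace the more basic octadecanolate, so the dihydrocoumarin is avoided provided the quench is cold and only weakly acidic.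

## Compound list

1 | methyl acetoacetate (methyl 3-oxobutanoate) | CC(=O)CC(=O)OC | starting material
2 | methyl 2-diazo-3-oxobutanoate | CC(=O)C(=[N+]=[N-])C(=O)OC | intermediate
3 | methyl 2-methoxy-3-oxobutanoate (racemic) | CC(=O)C(OC)C(=O)OC | intermediate
4 | methyl 2-methoxy-3-(trimethylsilyloxy)but-2-enoate (E/Z mixture) | CC(O[Si](C)(C)C)=C(OC)C(=O)OC | intermediate
5 | lithium 1,2-dimethoxy-3-(trimethylsilyloxy)buta-1,3-dien-1-olate (not isolated) | [Li+].[O-]C(OC)=C(OC)C(=C)O[Si](C)(C)C | intermediate
6 | 1,2-dimethoxy-1,3-bis(trimethylsilyloxy)buta-1,3-diene (either geometry at C1=C2) | C=C(O[Si](C)(C)C)C(OC)=C(OC)O[Si](C)(C)C | intermediate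
7 | nitromethane | C[N+](=O)[O-] | starting material
8 | octadecyl acrylate (octadecyl prop-2-enoate) | C=CC(=O)OCCCCCCCCCCCCCCCCCC | starting material
9 | octadecyl 4-nitrobutanoate | CCCCCCCCCCCCCCCCCCOC(=O)CCC[N+](=O)[O-] | intermediate
10 | formaldehyde (used as paraformaldehyde) | C=O | starting material
11 | octadecyl 5-hydroxy-4-nitropentanoate (racemic) | CCCCCCCCCCCCCCCCCCOC(=O)CCC(CO)[N+](=O)[O-] | intermediate
12 | octadecyl 5-(methanesulfonyloxy)-4-nitropentanoate (racemic, not isolated) | CCCCCCCCCCCCCCCCCCOC(=O)CCC(COS(C)(=O)=O)[N+](=O)[O-] | intermediate
13 | octadecyl 4-nitropent-4-enoate | C=C(CCC(=O)OCCCCCCCCCCCCCCCCCC)[N+](=O)[O-] | intermediate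
14 | octadecyl 3-[2,3-dimethoxy-1-nitro-2,4-bis(trimethylsilyloxy)cyclohex-3-en-1-yl]propanoate (racemic diastereomer mixture, not isolated) | CCCCCCCCCCCCCCCCCCOC(=O)CCC1([N+](=O)[O-])CCC(O[Si](C)(C)C)=C(OC)C1(OC)O[Si](C)(C)C | intermediate
15 | octadecyl 3-(3-methoxy-1-nitro-2,4-dioxocyclohexyl)propanoate (racemic; C3 epimers and enol forms) | CCCCCCCCCCCCCCCCCCOC(=O)CCC1([N+](=O)[O-])CCC(=O)C(OC)C1=O | intermediate
16 | octadecyl 3-(5-methoxy-4,6-dioxocyclohex-1-en-1-yl)propanoate (racemic, not isolated) | CCCCCCCCCCCCCCCCCCOC(=O)CCC1=CCC(=O)C(OC)C1=O | intermediate
17 | octadecyl 3-(2,4-dihydroxy-3-methoxyphenyl)propanoate | CCCCCCCCCCCCCCCCCCOC(=O)CCc1ccc(O)c(OC)c1O | target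

## Step count and risks

Total: 9 steps. Longest linear sequence: 6 steps (1, 2, 3, 4, 8, 9); the nitroalkene branch (5, 6, 7) joins at step 8.

**Step 8 (key step).** The most likely failure is that the reaction stops after the first C–C bond. The second bond has to join a quaternary nitro-bearing carbon to a fully substituted ketal carbon. Silyl transfer to the nitronate, or collapse through the hetero-Diels-Alder mode, would instead give an open-chain conjugate adduct after hydrolysis. Polymerisation of the nitroalkene and protodesilylation of the diene by adventitious moisture are further drains.

The fallback gives up the benzannulation and builds the side chain onto a bought ring. It sets out from 8 and rejoins the route at 17: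
- Commercial 2-methoxybenzene-1,3-diol is benzylated (BnBr, K2CO3, DMF) to 1,3-bis(benzyloxy)-2-methoxybenzene F1.
- Bromination with N-bromosuccinimide in MeCN, para to one benzyloxy group as is usual for 1,2,3-trialkoxybenzenes, gives 1,3-bis(benzyloxy)-4-bromo-2-methoxybenzene F2.
- Heck coupling of F2 with 8 (Pd(OAc)2, P(o-tol)3, Et3N, DMF, 100 °C) gives octadecyl (E)-3-[2,4-bis(benzyloxy)-3-methoxyphenyl]prop-2-enoate F3.
- Hydrogenation over 10% Pd/C in EtOAc saturates the alkene and removes both benzyl ethers to give 17.

**Step 9.** The elimination may stall. DBU first deprotonates the acidic C3–H to a stabilised diketonate, and the C6 hydrogens that must then be removed are not activated. Prolonged base treatment could also let traces of water or alcohol cleave the α-nitro ketone by a retro-Claisen ring opening.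

The fallback separates loss of nitrogen from aromatisation. It sets out from 15 and rejoins at 17:
- Radical denitration with Bu3SnH and azobisisobutyronitrile in toluene at 90 °C, reliable for tertiary α-nitro ketones, gives octadecyl 3-(3-methoxy-2,4-dioxocyclohexyl)propanoate F4.
- Dehydrogenation of F4 over 10% Pd/C in refluxing mesitylene under argon gives 17.

**Step 7.** The terminal nitroalkene may polymerise, or its double bond may migrate into the chain under the amine base, during dehydration or concentration.

The fallback avoids isolating 13. It sets out from 11 and rejoins at 15:
- Acetylation of 11 (Ac2O, trace H2SO4) gives the storable octadecyl 5-acetoxy-4-nitropentanoate F5.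
- F5 is stirred with diene 6 and anhydrous Na2CO3 in toluene at 60 °C, so that 13 is released slowly by loss of acetate and trapped as it forms.
- The same cold acid work-up as in step 8 then delivers 15.

**Step 6.** The nitroaldol may run on to a second hydroxymethylation at the still-acidic nitro-bearing carbon, or revert on work-up.

The fallback replaces the nitroaldol and dehydration by a Mannich route to 2-nitroalk-1-enes. It sets out from 9 and rejoins at 13:
- Compound 9, formaldehyde 10 and diethylamine condense to the Mannich base octadecyl 5-(diethylamino)-4-nitropentanoate F6.
- Warming the hydrochloride of F6 in toluene expels the amine salt and gives 13.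

## Further compounds

F1 | step 8 | 1,3-bis(benzyloxy)-2-methoxybenzene | COc1c(OCc2ccccc2)cccc1OCc1ccccc1
F2 | step 8 | 1,3-bis(benzyloxy)-4-bromo-2-methoxybenzene | COc1c(OCc2ccccc2)ccc(Br)c1OCc1ccccc1
F3 | step 8 | octadecyl (E)-3-[2,4-bis(benzyloxy)-3-methoxyphenyl]prop-2-enoate | CCCCCCCCCCCCCCCCCCOC(=O)/C=C/c1ccc(OCc2ccccc2)c(OC)c1OCc1ccccc1
F4 | step 9 | octadecyl 3-(3-methoxy-2,4-dioxocyclohexyl)propanoate (racemic, largely enolised) | CCCCCCCCCCCCCCCCCCOC(=O)CCC1CCC(=O)C(OC)C1=O
F5 | step 7 | octadecyl 5-acetoxy-4-nitropentanoate (racemic) | CCCCCCCCCCCCCCCCCCOC(=O)CCC(COC(C)=O)[N+](=O)[O-]
F6 | step 6 | octadecyl 5-(diethylamino)-4-nitropentanoate (racemic) | CCCCCCCCCCCCCCCCCCOC(=O)CCC(CN(CC)CC)[N+](=O)[O-]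
A1 | alternative 1 | 1-(benzyloxy)-4-bromo-2-methoxybenzene | COc1cc(Br)ccc1OCc1ccccc1
A2 | alternative 1 | [2-(1,3-dioxan-2-yl)ethyl]magnesium bromide | Br[Mg]CCC1OCCCO1
A3 | alternative 1 | 3-(benzyloxy)-6-[2-(1,3-dioxan-2-yl)ethyl]-2-methoxyphenol | COc1c(O)c(CCC2OCCCO2)ccc1OCc1ccccc1
A4 | alternative 1 | octadecan-1-ol | CCCCCCCCCCCCCCCCCCO
A5 | alternative 2 | 1,3-bis(benzyloxy)-2-methoxy-4-vinylbenzene | C=Cc1ccc(OCc2ccccc2)c(OC)c1OCc1ccccc1
A6 | alternative 2 | carbon monoxide | [C-]#[O+]
A7 | alternative 2 | octadecyl 3-[2,4-bis(benzyloxy)-3-methoxyphenyl]propanoate | CCCCCCCCCCCCCCCCCCOC(=O)CCc1ccc(OCc2ccccc2)c(OC)c1OCc1ccccc1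
A8 | alternative 3 | dioctadecyl 4-(2-methoxyacetyl)heptanedioate | COCC(=O)C(CCC(=O)OCCCCCCCCCCCCCCCCCC)CCC(=O)OCCCCCCCCCCCCCCCCCC
A9 | alternative 3 | octadecyl 3-(3-methoxy-2,4-dioxocyclohexyl)propanoate (racemic, largely enolised) | CCCCCCCCCCCCCCCCCCOC(=O)CCC1CCC(=O)C(OC)C1=O
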